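The readings were computed from invented constants; noise was put on by code.

E leaves the blue run, a closed isothermal flask of E and L, about twice as fast as the product D appears, and from that run the flasks winter and noon are to be reckoned.

| flask | E | L | remark | time |
|---|---|---|---|---|
| blue | 1.5 M | 2 M | run made earlier |  |
| winter | 1.5 M | 1.50 M |  | 30 h |
| noon | 1.5 M | 2.20 M |  | 30 h |

- blue (time / h: E / %, D / %): 3.00: 78.6, 12.8; 6.00: 59.7, 21.2; 10.0: 49.6, 27.0; 12.0: 41.8, 29.3; 15.0: 36.5, 32.3

(each reading ± 1 percentage point)

- the numbers in the tables scatter with a standard deviation of 1 percentage point
- a reading or a percentage of D counts all its forms, free or not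
- what has gone from E into another species counts as reacted, even if it can come back
- a reading of E is of its free form alone

- part of the E that has reacted at the end, winter
- part of the E that has reacted at the end, noon
- what raising the concentration of L from its lowest to its highest value here does to the part of the E that has reacted (changes below 5 percentage points count as none) (it rises / no change / it falls)

The blue run holds no reading of L, so this reckoning takes the rate of loss of E as second-order and lets L fall one for one with E, an assumption resting on one run. The last blue reading then gives 0.0481 M⁻¹ h⁻¹ for κ, the rate of loss of E divided by the product of the concentrations of E and L, a reading that carries the scatter of that point.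

In winter the rate starts at 0.108 M h⁻¹, a pace that, if held, would turn over 2.17 times the E charged within 30 h. But in this reckoning E and L start equal and fall together, so by then each stands at the factor 0.316 of its charge and the rate at 0.0997 of its start, and this accumulated slowing gives 68.4 % reacted.

With unequal charges, ln([E]/[L]) moves at the steady rate κ([E]−[L]), which gives noon 84.6 %, more than winter. The forecast reads the loss as “D tightly capturing a second E as a complex”, one L per two E, where this reckoning has one L per E, and it gives 75 % for winter and 88 % for noon, both higher than this reckoning; of raising L it says: it rises.

The flasks give 68.2 % in winter and 82.7 % in noon, and of raising L the answer is: it rises, by 14 percentage points.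

    E + L → Z + D (k = 0.0250 M⁻¹ h⁻¹)
    L + Z ⇌ X, settled at all times (K = 28.0 M⁻¹)
    E + D ⇌ Q, settled at all times (K = 30.0 M⁻¹)

In winter the half-life of L by the step from E + L to Z + D lengthens from 28 h at 7.21 h to 58 h at 30.0 h, about twice as long, and 76 % of that step's turnover up to 30.0 h lies behind it at 15.0 h, where κ gives free E 48.0 % and winter holds 47.7 %. In the neighbour of winter charged with 0.38 M of L, the limiting reagent at 0.253 equiv, κ gives 21.4 % of E reacted, and that flask stands at 23.1 %.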